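**Retrosynthetic overview**
1. Ring numbering: C1 (Me, vinyl), C2 (CH2), C3 (O-acyl), C4 (acrylic acid), C5 (OH), C6 (hydroxypropenyl).
2. Endgame: C5–OH and the C6 allylic alcohol are released together from a cis-fused 2-methoxy-3-methylenetetrahydrofuran (ring B). The acrylic acid comes from a C4 isopropenyl group. The C3 ester comes from (Z)-4-acetoxy-2-methylbut-2-enoic acid (fragment 1, made by Pd carbonylation).
3. Key disconnection: C6–C(sp2) and C1–vinyl are formed in one nickel/photoredox cyclisation–vinylation. The substrate is a 2-bromoallyl acetal tethered at C5–O, and the partner is vinyl triflate (fragment 3).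
4. Ring A comes from RCM (C6=C1) of an acyclic triene. C2–C3 is made by iridium-catalysed methallylation, C4–C5 by a deconjugative Evans syn aldol, and the tether from methoxyallene (fragment 2).
5. Ring order: ring A (step 12), then temporary ring B (step 13), which is opened in step 17.

Assumption: the acetal carbon created in step 9 is carried as an inconsequential epimer mixture (no descriptor in the SMILES) and is destroyed in step 17.

**Fragment 1 (side-chain acid)**

Step 1
Reactants: 1 but-2-yn-1-ol
Product: 3 (Z)-3-iodobut-2-en-1-ol, via cyclic alkenylalanate 2 (not isolated)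
Conditions: NaAlH2(OCH2CH2OMe)2, THF, 0 °C to rt; then I2, THF, −78 °C
Reagents that add atoms: iodine, [I][I]; sodium bis(2-methoxyethoxy)aluminium dihydride, [Na+].[AlH2-](OCCOC)OCCOC (its atoms stay in 2 only)
Why: Hydroxyl-directed trans-hydroalumination of the propargylic alcohol places aluminium on C3 cis to the CH2O group, and iodinolysis with retention fixes the Z geometry.

Step 2
Reactants: 3 (Z)-3-iodobut-2-en-1-ol
Product: 4 (Z)-3-iodobut-2-en-1-yl acetate
Conditions: Ac2O, pyridine, DMAP (cat.), CH2Cl2, 0 °C
Reagents that add atoms: acetic anhydride, CC(=O)OC(C)=O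
Why: Standard O-acetylation installs the acetate before any carboxyl group exists, so butenolide formation is impossible and the alkene geometry is untouched.

Step 3
Reactants: 4 (Z)-3-iodobut-2-en-1-yl acetate
Product: 5 2-(trimethylsilyl)ethyl (Z)-4-acetoxy-2-methylbut-2-enoate
Conditions: Pd(OAc)2 (5 mol %), PPh3 (10 mol %), CO (1 atm), Me3SiCH2CH2OH, Et3N, DMF, 45 °C
Reagents that add atoms: carbon monoxide, [C-]#[O+]; 2-(trimethylsilyl)ethanol, C[Si](C)(C)CCO
Why: Palladium-catalysed alkoxycarbonylation of an alkenyl iodide works because oxidative addition of zerovalent palladium into C–I is far faster than ionisation of the allylic acetate, and CO insertion and alcoholysis proceed with retention to give the Z ester.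

Step 4
Reactants: 5 2-(trimethylsilyl)ethyl (Z)-4-acetoxy-2-methylbut-2-enoate
Product: 6 (Z)-4-acetoxy-2-methylbut-2-enoic acid
Conditions: Bu4NF, THF, 0 °C; cold 1 M HCl work-up
Reagents that add atoms: none
Why: Fluoride-triggered β-elimination of the 2-(trimethylsilyl)ethyl ester frees the acid under non-hydrolytic conditions that spare the acetate and the Z alkene.

**Fragment 2 (tether)**

Step 5
Reactants: 7 3-methoxyprop-1-yne
Product: 8 1-methoxypropa-1,2-diene (methoxyallene)
Conditions: KOt-Bu (cat.), neat, 70 °C, distil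
Reagents that add atoms: none
Why: Base-catalysed propargyl–allenyl isomerisation is driven by conjugation of the allene with oxygen and creates no stereocentre.

**Fragment 3 (vinyl donor)**

Step 6
Reactants: 9 tetrahydrofuran
Product: 11 ethenyl trifluoromethanesulfonate (vinyl triflate), via lithium ethenolate 10 (not isolated)
Conditions: n-BuLi, hexanes, 35 °C; then PhNTf2, 0 °C; bulb-to-bulb distillation
Reagents that add atoms: N-phenylbis(trifluoromethanesulfonimide), O=S(=O)(N(c1ccccc1)S(=O)(=O)C(F)(F)F)C(F)(F)F; n-butyllithium, [Li]CCCC (lithium stays in 10 only)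
Why: α-Lithiated THF undergoes cycloreversion to ethene and the lithium enolate of acetaldehyde, which is O-triflated (enolate triflation).

**Core**

Step 7
Reactants: 12 3-methylbut-2-enoyl chloride
Product: 13 (S)-4-benzyl-3-(3-methylbut-2-enoyl)oxazolidin-2-one
Conditions: (S)-4-benzyloxazolidin-2-one, n-BuLi, THF, −78 °C; then 12, −78 to 0 °C
Reagents that add atoms: (S)-4-benzyloxazolidin-2-one, O=C1N[C@@H](Cc2ccccc2)CO1
Why: N-acylation of the lithiated Evans auxiliary is a simple nucleophilic acyl substitution, and the stereocentre comes from the reagent.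

Step 8
Reactants: 13 (S)-4-benzyl-3-(3-methylbut-2-enoyl)oxazolidin-2-one; 14 acrolein
Product: 16 (S)-4-benzyl-3-[(2S,3R)-3-hydroxy-2-(prop-1-en-2-yl)pent-4-enoyl]oxazolidin-2-one, via boron dienolate 15 (not isolated)
Conditions: Bu2BOTf, Et3N, CH2Cl2, −78 to 0 °C; then 14, −78 °C; H2O2, MeOH, pH 7 buffer
Reagents that add atoms: dibutylboron triflate, CCCCB(CCCC)OS(=O)(=O)C(F)(F)F (its atoms stay in 15 only)
Why: In this deconjugative Evans syn aldol, soft enolisation removes a γ-proton to give the Z boron dienolate, which reacts at its α-carbon through a Zimmerman–Traxler chair opposite the benzyl group, setting C4 and C5 (2S,3R) and unveiling the isopropenyl group.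

Step 9
Reactants: 16 aldol adduct; 8 methoxyallene
Product: 17 (S)-4-benzyl-3-[(2S,3R)-3-(2-bromo-1-methoxyallyloxy)-2-(prop-1-en-2-yl)pent-4-enoyl]oxazolidin-2-one
Conditions: 8 (3 equiv), NBS, CH2Cl2, −78 to −20 °C
Reagents that add atoms: N-bromosuccinimide, O=C1CCC(=O)N1Br
Why: In this Ueno–Stork-type haloacetalisation, NBS brominates the central carbon of the electron-rich allene much faster than the other alkenes and the C5 hydroxyl traps the oxocarbenium ion, giving an acetal that serves as both protecting group and radical tether.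

Step 10
Reactants: 17 bromoallyl acetal imide
Product: 18 (2R,3R)-3-(2-bromo-1-methoxyallyloxy)-2-(prop-1-en-2-yl)pent-4-en-1-ol
Conditions: LiBH4, MeOH (1 equiv), Et2O, 0 °C
Reagents that add atoms: none
Why: Reductive removal of the auxiliary (imide reduction) leaves the acetal, the alkenyl bromide and both stereocentres untouched.

Step 11
Reactants: 18 primary alcohol; 19 3-chloro-2-methylprop-1-ene
Product: 20 (4S,5R,6R)-6-(2-bromo-1-methoxyallyloxy)-2-methyl-5-(prop-1-en-2-yl)octa-1,7-dien-4-ol
Conditions: [Ir(cod)Cl]2 (2.5 mol %), (S)-SEGPHOS (5 mol %; ligand antipode chosen for Si-face addition), 4-cyano-3-nitrobenzoic acid (10 mol %), K3PO4, THF, 65 °C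
Reagents that add atoms: none
Why: In this iridium-catalysed transfer-hydrogenative carbonyl methallylation from the alcohol oxidation level, the catalyst dehydrogenates the carbinol C–H and the chiral methallyliridium adds to the Si face of the transient aldehyde through a closed chair (catalyst control, Felkin-matched), setting C3 as S.

Step 12
Reactants: 20 acyclic triene alcohol
Product: 21 (1S,5R,6R)-5-(2-bromo-1-methoxyallyloxy)-3-methyl-6-(prop-1-en-2-yl)cyclohex-3-en-1-ol
Conditions: second-generation Hoveyda–Grubbs catalyst (5 mol %), CH2Cl2 (5 mM), 40 °C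
Reagents that add atoms: none
Why: Ring-closing metathesis of the C6 vinyl group and the methallyl alkene closes ring A as the only unstrained six-membered option, because the isopropenyl and 2-bromoalkene groups are too hindered or deactivated to compete, and no stereocentre is touched.

Step 13
Reactants: 21 tethered cyclohexenol; 11 vinyl triflate
Product: 22 (3aS,4R,6S,7R,7aR)-4-ethenyl-2-methoxy-4-methyl-3-methylidene-7-(prop-1-en-2-yl)octahydro-1-benzofuran-6-ol
Conditions: 11 (3 equiv), Ni(TMHD)2 (nickel bis(2,2,6,6-tetramethylheptane-3,5-dionate), 10 mol %), [Ir{dF(CF3)ppy}2(dtbbpy)]PF6 (1 mol %), (Me3Si)3SiOH (1.5 equiv), Na2CO3, acetone/PhCF3 1:1 (0.02 M), 450 nm LEDs, 25 °C; KF/MeOH work-up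
Reagents that add atoms: none
Why: Proposed new method: a silyl-radical/nickel metallaphotoredox alkenyl-vinylation of an alkene, in which the excited iridium photocatalyst oxidises the deprotonated silanol and the resulting silicon radical (after radical Brook shift) abstracts bromine from the C(sp2)–Br bond of 21; the σ-vinyl radical closes 5-exo onto C6 on the face of the C5–O tether (cis-fused ring B, C6 set); the tertiary C1 radical is captured on the convex face, anti to the new axial C6–C bond, by the vinyl–nickel species formed from zerovalent nickel and the far more reactive, bromine-free electrophile 11; reductive elimination from trivalent nickel then forges the quaternary C1–vinyl bond (net trans-diaxial dicarbofunctionalisation) and the reduced photocatalyst returns monovalent nickel to zerovalent nickel; the closest known reaction types are silyl-radical-mediated nickel/photoredox cross-electrophile coupling of alkyl bromides, silyl-radical bromine abstraction from aryl bromides in copper/photoredox catalysis, tin-hydride 5-exo cyclisation of 2-bromoallyl acetals and nickel-diketonate-catalysed arylation of tertiary radicals.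

Step 14
Reactants: 22 bicyclic alcohol; 6 (Z)-4-acetoxy-2-methylbut-2-enoic acid
Product: 24 C3 (Z)-4-acetoxy-2-methylbut-2-enoate of 22 (ring stereocentres unchanged), via mixed anhydride 23 (not isolated)
Conditions: 6, 2,4,6-Cl3C6H2COCl, Et3N, toluene, rt; then 22, DMAP (0.2 equiv), rt to 40 °C
Reagents that add atoms: 2,4,6-trichlorobenzoyl chloride, O=C(Cl)c1c(Cl)cc(Cl)cc1Cl (its atoms stay in 23 only)
Why: Yamaguchi esterification acylates the only free hydroxyl (equatorial C3–OH) with retention at C3, and the low DMAP loading preserves the Z (angelate-type) geometry.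

Step 15
Reactants: 24 ester
Product: 25 allylic alcohol (C4 substituent now 3-hydroxyprop-1-en-2-yl)
Conditions: SeO2 (0.3 equiv), t-BuOOH (3 equiv, decane), CH2Cl2, 0 °C to rt
Reagents that add atoms: tert-butyl hydroperoxide (terminal oxygen source), CC(C)(C)OO; selenium dioxide (oxygen relay), O=[Se]=O
Why: Catalytic SeO2 allylic oxidation (ene reaction then [2,3]-shift) attacks the most electron-rich 1,1-disubstituted alkene at its methyl group, since the vinyl group has no allylic hydrogen and the other alkenes are deactivated by acetal or ester groups.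

Step 16
Reactants: 25 allylic alcohol
Product: 27 acrylic acid (C4 substituent now 1-carboxyethenyl), via enal 26 (not isolated)
Conditions: MnO2, CH2Cl2, rt, filter; then NaClO2, NaH2PO4, 2-methylbut-2-ene, t-BuOH/H2O, 0 °C
Reagents that add atoms: sodium chlorite, [Na+].[O-]Cl=O
Why: Chemoselective MnO2 oxidation of the only free (allylic) alcohol followed by Pinnick oxidation of the crude enal gives the acrylic acid without touching the alkenes, the esters or the acetal.

Step 17
Reactants: 27 acrylic acid acetal
Product: 29 CNP0261293.4 (target), via lactol 28 (not isolated)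
Conditions: AcOH/THF/H2O 3:1:1, 30 °C, evaporate; then NaBH4, CeCl3·7H2O, MeOH, −40 °C; cold pH 5 buffer work-up
Reagents that add atoms: water, O
Why: Mild acid hydrolysis of the allylic cyclic acetal gives the lactol, whose open hydroxy-enal form undergoes Luche 1,2-reduction, releasing C5–OH and the allylic CH2OH together while the esters and the carboxylate stay intact and no stereocentre is affected.

**Compound list**
1 | but-2-yn-1-ol | CC#CCO | starting material
2 | sodium cyclic alkenylalanate (five-membered C–Al–O ring, two 2-methoxyethoxy ligands) | CC1=CCO[Al-]1(OCCOC)OCCOC.[Na+] | intermediate (not isolated)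
3 | (Z)-3-iodobut-2-en-1-ol | C/C(I)=C/CO | intermediate
4 | (Z)-3-iodobut-2-en-1-yl acetate | C/C(I)=C/COC(C)=O | intermediate
5 | 2-(trimethylsilyl)ethyl (Z)-4-acetoxy-2-methylbut-2-enoate | C[Si](C)(C)CCOC(=O)/C(C)=C\COC(C)=O | intermediate
6 | (Z)-4-acetoxy-2-methylbut-2-enoic acid | OC(=O)/C(C)=C\COC(C)=O | intermediate
7 | 3-methoxyprop-1-yne | COCC#C | starting material
8 | 1-methoxypropa-1,2-diene | COC=C=C | intermediate
9 | tetrahydrofuran | C1CCOC1 | starting material
10 | lithium ethenolate | [Li+].[O-]C=C | intermediate (not isolated)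
11 | ethenyl trifluoromethanesulfonate | C=COS(=O)(=O)C(F)(F)F | intermediate
12 | 3-methylbut-2-enoyl chloride | CC(C)=CC(=O)Cl | starting material
13 | (S)-4-benzyl-3-(3-methylbut-2-enoyl)oxazolidin-2-one | CC(C)=CC(=O)N1[C@@H](Cc2ccccc2)COC1=O | intermediate
14 | acrolein | C=CC=O | starting material
15 | Z dibutylboron dienolate of 13 | C=C(C)/C=C(\OB(CCCC)CCCC)N1[C@@H](Cc2ccccc2)COC1=O | intermediate (not isolated)
16 | (S)-4-benzyl-3-[(2S,3R)-3-hydroxy-2-(prop-1-en-2-yl)pent-4-enoyl]oxazolidin-2-one | O=C(N1[C@@H](Cc2ccccc2)COC1=O)[C@@H](C(C)=C)[C@H](O)C=C | intermediate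
17 | (S)-4-benzyl-3-[(2S,3R)-3-(2-bromo-1-methoxyallyloxy)-2-(prop-1-en-2-yl)pent-4-enoyl]oxazolidin-2-one (acetal epimers) | O=C(N1[C@@H](Cc2ccccc2)COC1=O)[C@@H](C(C)=C)[C@H](OC(OC)C(Br)=C)C=C | intermediate
18 | (2R,3R)-3-(2-bromo-1-methoxyallyloxy)-2-(prop-1-en-2-yl)pent-4-en-1-ol | OC[C@@H](C(C)=C)[C@H](OC(OC)C(Br)=C)C=C | intermediate
19 | 3-chloro-2-methylprop-1-ene | C=C(C)CCl | starting material
20 | (4S,5R,6R)-6-(2-bromo-1-methoxyallyloxy)-2-methyl-5-(prop-1-en-2-yl)octa-1,7-dien-4-ol | C=C(C)C[C@H](O)[C@@H](C(C)=C)[C@H](OC(OC)C(Br)=C)C=C | intermediate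
21 | (1S,5R,6R)-5-(2-bromo-1-methoxyallyloxy)-3-methyl-6-(prop-1-en-2-yl)cyclohex-3-en-1-ol | CC1=C[C@@H](OC(OC)C(Br)=C)[C@H](C(C)=C)[C@@H](O)C1 | intermediate
22 | (3aS,4R,6S,7R,7aR)-4-ethenyl-2-methoxy-4-methyl-3-methylidene-7-(prop-1-en-2-yl)octahydro-1-benzofuran-6-ol | C=C[C@@]1(C)C[C@H](O)[C@@H](C(C)=C)[C@H](OC(OC)C2=C)[C@@H]12 | intermediate
23 | (Z)-4-acetoxy-2-methylbut-2-enoic 2,4,6-trichlorobenzoic anhydride | O=C(OC(=O)/C(C)=C\COC(C)=O)c1c(Cl)cc(Cl)cc1Cl | intermediate (not isolated)
24 | C3 (Z)-4-acetoxy-2-methylbut-2-enoate of 22 | C=C[C@@]1(C)C[C@H](OC(=O)/C(C)=C\COC(C)=O)[C@@H](C(C)=C)[C@H](OC(OC)C2=C)[C@@H]12 | intermediate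
25 | 24 with C4 3-hydroxyprop-1-en-2-yl group | C=C[C@@]1(C)C[C@H](OC(=O)/C(C)=C\COC(C)=O)[C@@H](C(=C)CO)[C@H](OC(OC)C2=C)[C@@H]12 | intermediate
26 | 24 with C4 3-oxoprop-1-en-2-yl group (enal) | C=C[C@@]1(C)C[C@H](OC(=O)/C(C)=C\COC(C)=O)[C@@H](C(=C)C=O)[C@H](OC(OC)C2=C)[C@@H]12 | intermediate (not isolated)
27 | 24 with C4 1-carboxyethenyl group | C=C[C@@]1(C)C[C@H](OC(=O)/C(C)=C\COC(C)=O)[C@@H](C(=C)C(=O)O)[C@H](OC(OC)C2=C)[C@@H]12 | intermediate
28 | lactol of 27 (OMe replaced by OH) | C=C[C@@]1(C)C[C@H](OC(=O)/C(C)=C\COC(C)=O)[C@@H](C(=C)C(=O)O)[C@H](OC(O)C2=C)[C@@H]12 | intermediate (not isolated)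
29 | 2-[(1S,2R,3S,4R,6S)-6-{[(Z)-4-acetoxy-2-methylbut-2-enoyl]oxy}-4-ethenyl-2-hydroxy-3-(3-hydroxyprop-1-en-2-yl)-4-methylcyclohexyl]prop-2-enoic acid | C=C[C@@]1(C)C[C@H](OC(=O)/C(C)=C\COC(C)=O)[C@@H](C(=C)C(=O)O)[C@H](O)[C@@H]1C(=C)CO | target

**Step count**
- Total step count: 17.
- Longest linear sequence: 11 steps (steps 7–17, from 12 to 29).

**Steps most likely to fail**

- **Step 13 (the proposed new reaction).**
  - Risks:
    - Nickel may insert directly into the C–Br bond of 21, giving uncyclised diene.
    - The vinyl radical may undergo a 1,5-hydrogen shift from C4–H.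
    - The silicon radical may add to alkenes.
    - The tertiary radical may lose hydrogen instead of being captured.
  - Fallback (known chemistry), setting out from 21: irradiate 21 with (Bu3Sn)2 and (E)-1,2-bis(phenylsulfonyl)ethene in dilute benzene. The tin radical abstracts bromine and the same 5-exo cyclisation follows. The tertiary radical then adds to the disulfone on the convex face and expels a sulfonyl radical, giving the (E)-vinyl sulfone F1. Reductive desulfonylation of F1 with sodium amalgam, Na(Hg), and Na2HPO4 in MeOH at −20 °C returns to the route at 22.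

- **Step 11.**
  - Risk: the transient α-isopropenyl-β-alkoxy aldehyde may epimerise, conjugate or eliminate at 65 °C in the presence of K3PO4.
  - Fallback, setting out from 18: NaHCO3-buffered Dess–Martin oxidation at 0 °C gives the aldehyde F2, which is used at once. It is treated with methallyltributylstannane under (S)-BINOL/Ti(Oi-Pr)4 catalysis (4 Å molecular sieves, CH2Cl2, −20 °C). This low-temperature Lewis-acid-catalysed Keck methallylation returns to the route at 20.

- **Step 15.**
  - Risk: SeO2 may oxidise other allylic positions, over-oxidise the substrate or degrade the acetal.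
  - Fallback, setting out from 24: ene-type chlorination with NaOCl/CeCl3·7H2O (CH2Cl2/H2O, 0 °C) gives the allylic chloride F3. Kornblum oxidation of F3 (DMSO, NaHCO3, NaI cat., 40 °C) returns to the route at the enal 26, which goes straight into the Pinnick stage of step 16.

**Further compounds**
F1 | step 13 | 22 with the C1 vinyl group replaced by (E)-2-(phenylsulfonyl)ethenyl | O=S(=O)(/C=C/[C@@]1(C)C[C@H](O)[C@@H](C(C)=C)[C@H](OC(OC)C2=C)[C@@H]12)c3ccccc3
F2 | step 11 | (2S,3R)-3-(2-bromo-1-methoxyallyloxy)-2-(prop-1-en-2-yl)pent-4-enal | O=C[C@@H](C(C)=C)[C@H](OC(OC)C(Br)=C)C=C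
F3 | step 15 | 24 with C4 3-chloroprop-1-en-2-yl group | C=C[C@@]1(C)C[C@H](OC(=O)/C(C)=C\COC(C)=O)[C@@H](C(=C)CCl)[C@H](OC(OC)C2=C)[C@@H]12
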